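The labdane bicycle is disconnected across C5–C10 and C8–C9. C2–C5 of ring A, with the C3 oxygen and the C4 gem-dimethyl group, are the carbon chain of (S)-pantolactone; with C1 they form a four-atom tether between a C5–C8 2-silyloxydiene and the C9=C10 (E)-enal. One intramolecular Diels–Alder reaction closes rings A and B together and sets C5, C8, C9 and C10, leaving a C6–C7 enol ether as the handle for the C7–C8 alkene and the C11 aldehyde for the side chain. The precursor is the open-chain trienal 16, carrying C2-OTBS, C3-OPMB and the C7 silyl dienol ether, whose diene is installed before the aldehyde is unveiled.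

Key step: step 13

Assumption: labdane numbering is used for every intermediate (ring carbons C1–C10, side chain C11–C16, C17 on C8, C18 and C19 on C4, C20 on C10); C2 is a stereocentre only until it becomes the ketone in step 22.

Step 1
Reactants: 1 (S)-pantolactone
Product: 2 (2S)-3,3-dimethylbutane-1,2,4-triol
Conditions: LiAlH4, THF, 0 °C → reflux
Reagents that add atoms: none
Why: Hydride reduction of the lactone to the diol does not involve the carbinol centre (future C3), which keeps its configuration.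

Step 2
Reactants: 2 (2S)-3,3-dimethylbutane-1,2,4-triol
Product: 3 [(2S,4S)-2-(4-methoxyphenyl)-5,5-dimethyl-1,3-dioxan-4-yl]methanol
Conditions: 4-MeOC6H4CH(OMe)2, camphorsulfonic acid (cat.), CH2Cl2, rt
Reagents that add atoms: 4-methoxybenzaldehyde dimethyl acetal, COc1ccc(cc1)C(OC)OC
Why: Acid-catalysed transacetalisation under thermodynamic control should tie O3 and O5 into the six-membered arylidene acetal (aryl and CH2OH equatorial, helped by the gem-dimethyl group) and leave the C2 hydroxyl free; the acetal carbon is set by equilibration and disappears in step 4.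

Step 3
Reactants: 3 [(2S,4S)-2-(4-methoxyphenyl)-5,5-dimethyl-1,3-dioxan-4-yl]methanol
Product: 4 triethylsilyl ether of 3
Conditions: Et3SiCl, imidazole, CH2Cl2, 0 °C
Reagents that add atoms: chlorotriethylsilane, CC[Si](Cl)(CC)CC
Why: Silylation of the only free hydroxyl; TES is chosen because a primary TES ether survives i-Bu2AlH, Dess–Martin and olefination conditions and can be oxidised directly to the aldehyde in step 7.

Step 4
Reactants: 4 triethylsilyl ether of 3
Product: 5 (3S)-3-[(4-methoxybenzyl)oxy]-2,2-dimethyl-4-[(triethylsilyl)oxy]butan-1-ol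
Conditions: i-Bu2AlH, CH2Cl2, −78 → 0 °C; KNaC4H4O6 work-up
Reagents that add atoms: none
Why: Reductive opening of the arylidene acetal: aluminium binds the less hindered primary oxygen (O5) and hydride adds to the oxocarbenium ion, so that the PMB group should stay on O3 and the C5 hydroxyl is freed.

Step 5
Reactants: 5 (3S)-3-[(4-methoxybenzyl)oxy]-2,2-dimethyl-4-[(triethylsilyl)oxy]butan-1-ol
Product: 6 (3S)-3-[(4-methoxybenzyl)oxy]-2,2-dimethyl-4-[(triethylsilyl)oxy]butanal
Conditions: Dess–Martin periodinane, pyridine, CH2Cl2, rt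
Reagents that add atoms: none
Why: Dess–Martin oxidation of the neopentyl alcohol gives an aldehyde without α-hydrogen, so neither epimerisation nor elimination of the C3 ether is possible.

Step 6
Reactants: 6 (3S)-3-[(4-methoxybenzyl)oxy]-2,2-dimethyl-4-[(triethylsilyl)oxy]butanal; 7 diethyl (2-oxobutyl)phosphonate
Product: 8 (4E,7S)-7-[(4-methoxybenzyl)oxy]-6,6-dimethyl-8-[(triethylsilyl)oxy]oct-4-en-3-one
Conditions: NaH, THF, 0 °C → rt
Reagents that add atoms: diethyl (2-oxobutyl)phosphonate 7, CCC(=O)CP(=O)(OCC)OCC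
Why: Horner–Wadsworth–Emmons olefination of a non-enolisable aldehyde with a stabilised keto phosphonate anion should give the (E)-enone C5=C6 with the C7 carbonyl and the C8–C17 ethyl group in place.

Step 7
Reactants: 8 (4E,7S)-7-[(4-methoxybenzyl)oxy]-6,6-dimethyl-8-[(triethylsilyl)oxy]oct-4-en-3-one
Product: 9 (2S,4E)-2-[(4-methoxybenzyl)oxy]-3,3-dimethyl-6-oxooct-4-enal
Conditions: (COCl)2, DMSO, CH2Cl2, −78 → −40 °C; Et3N, −78 → 0 °C
Reagents that add atoms: none
Why: Under Swern conditions a primary TES ether is converted directly into the aldehyde (silyl transfer to chloride, then fragmentation of the alkoxysulfonium ylide); the α-alkoxy aldehyde is used crude and cold so that C3 is not epimerised.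

Step 8
Reactants: 10 methyl 3-methylbut-2-enoate
Product: 12 [(1-methoxy-3-methylbuta-1,3-dien-1-yl)oxy]trimethylsilane, via lithium dienolate 11 (not isolated)
Conditions: LiN(i-Pr)2, THF, −78 °C; Me3SiCl
Reagents that add atoms: chlorotrimethylsilane, C[Si](C)(C)Cl
Why: γ-Deprotonation of the ester gives the extended lithium dienolate, which is trapped on oxygen to give the silyl ketene acetal needed for the vinylogous aldol.

Step 9
Reactants: 9 (2S,4E)-2-[(4-methoxybenzyl)oxy]-3,3-dimethyl-6-oxooct-4-enal; 12 [(1-methoxy-3-methylbuta-1,3-dien-1-yl)oxy]trimethylsilane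
Product: 13 methyl (2E,5S,6S,8E)-5-hydroxy-6-[(4-methoxybenzyl)oxy]-3,7,7-trimethyl-10-oxododeca-2,8-dienoate
Conditions: MgBr2·OEt2, CH2Cl2, −78 → −20 °C
Reagents that add atoms: silyl dienolate 12, C=C(C)C=C(OC)O[Si](C)(C)C
Why: Vinylogous Mukaiyama aldol under chelation control: magnesium bridges the aldehyde oxygen and the PMB ether, the γ-carbon of the dienolate attacks the face away from the quaternary C4, which should set C2 syn to C3 (5S,6S), and the s-trans dienolate gives the (E)-enoate; the enone is spared because its β-carbon C5 is neopentyl.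

Step 10
Reactants: 13 methyl (2E,5S,6S,8E)-5-hydroxy-6-[(4-methoxybenzyl)oxy]-3,7,7-trimethyl-10-oxododeca-2,8-dienoate
Product: 14 methyl (2E,5S,6S,8E,10Z)-5,10-bis[(tert-butyldimethylsilyl)oxy]-6-[(4-methoxybenzyl)oxy]-3,7,7-trimethyldodeca-2,8,10-trienoate
Conditions: t-BuMe2SiOTf, Et3N, CH2Cl2, −78 → 0 °C
Reagents that add atoms: tert-butyldimethylsilyl trifluoromethanesulfonate, CC(C)(C)[Si](C)(C)OS(=O)(=O)C(F)(F)F
Why: One operation silylates the C2 hydroxyl and converts the ethyl enone into its (Z)-2-silyloxydiene (soft enolisation, only the C8 hydrogens are available); it is done at the ester stage because an enal with γ-hydrogens would itself be turned into a silyl dienol ether.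

Step 11
Reactants: 14 methyl (2E,5S,6S,8E,10Z)-5,10-bis[(tert-butyldimethylsilyl)oxy]-6-[(4-methoxybenzyl)oxy]-3,7,7-trimethyldodeca-2,8,10-trienoate
Product: 15 (2E,5S,6S,8E,10Z)-5,10-bis[(tert-butyldimethylsilyl)oxy]-6-[(4-methoxybenzyl)oxy]-3,7,7-trimethyldodeca-2,8,10-trien-1-ol
Conditions: i-Bu2AlH, CH2Cl2, −78 °C; KNaC4H4O6 work-up
Reagents that add atoms: none
Why: 1,2-Reduction of the enoate by the aluminium hydride gives the allylic alcohol; silyl ether, silyl dienol ether and PMB ether are inert to the hydride and to the neutral tartrate work-up.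

Step 12
Reactants: 15 (2E,5S,6S,8E,10Z)-5,10-bis[(tert-butyldimethylsilyl)oxy]-6-[(4-methoxybenzyl)oxy]-3,7,7-trimethyldodeca-2,8,10-trien-1-ol
Product: 16 (2E,5S,6S,8E,10Z)-5,10-bis[(tert-butyldimethylsilyl)oxy]-6-[(4-methoxybenzyl)oxy]-3,7,7-trimethyldodeca-2,8,10-trienal
Conditions: MnO2, CH2Cl2, rt
Reagents that add atoms: none
Why: MnO2 oxidises only the allylic alcohol, under neutral conditions that spare the acid-sensitive silyloxydiene and keep the (E)-geometry of the enal.

Step 13
Reactants: 16 (2E,5S,6S,8E,10Z)-5,10-bis[(tert-butyldimethylsilyl)oxy]-6-[(4-methoxybenzyl)oxy]-3,7,7-trimethyldodeca-2,8,10-trienal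
Product: 17 trans-decalin aldehyde (2-OTBS and 3-OPMB equatorial; C6=C7 OTBS enol ether; C8 methyl, C9 formyl and C20 cis; H-5 trans to C20)
Conditions: Me2AlCl, CH2Cl2 (0.005 M), −78 → −20 °C
Reagents that add atoms: none
Why: Me2AlCl binds the aldehyde and lowers the dienophile LUMO, so that the (E)-enal C9=C10 should add suprafacially to the s-cis diene C5–C8 in a concerted, asynchronous [4+2] cycloaddition; the closest known reaction type is the Lewis-acid-promoted intramolecular Diels–Alder reaction of 1,7,9-decatrienals to trans-decalins. Ring B closes as the new cyclohexene of the cycloaddition (bonds C8–C9 and C5–C10), and ring A closes at the same moment as the six-membered ring spanned by the four-atom tether C1–C4, which adopts a chair. C9 and C10 follow from the (E)-enal (C11 cis to C20), C8 from the (Z)-enol ether (C17 on the outside of the diene) together with the endo position of the formyl group, and C5 from that same aldehyde-endo transition state, which gives the trans ring fusion. The absolute sense comes from C3 (from pantolactone) and C2, whose OPMB and OTBS groups sit equatorial on the chair tether and so select one face of the diene. The step needs endo over exo and one π-face: the first should be secured by the overlap of the complexed carbonyl with C6–C7, which the Lewis acid strengthens, the second by the equatorial preference of the two ethers beside the C4 gem-dimethyl group. The tether, not the silyloxy group, fixes the regiochemistry (the C7 oxygen and C11 end up 1,3), so polar side reactions of the enol ether (aldol at C11, conjugate addition at C10) would need 11- or 9-membered rings and are kept intermolecular and slow by dilution, while Me2AlCl also scavenges protic acid that would cleave the enol ether.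

Step 14
Reactants: 17 trans-decalin aldehyde; 18 dimethyl (2-oxopropyl)phosphonate
Product: 19 (11E)-enone (C9–CH=CH–C(=O)CH3; rest as in 17)
Conditions: LiCl, i-Pr2NEt, MeCN, rt
Reagents that add atoms: dimethyl (2-oxopropyl)phosphonate 18, COP(=O)(OC)CC(C)=O
Why: Horner–Wadsworth–Emmons olefination under mild LiCl/amine conditions should convert the hindered aldehyde into the (E)-enone without epimerising C9, whose hydrogen is α to a carbonyl only until this step; the silyl enol ether is stable to the weak base.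

Step 15
Reactants: 19 (11E)-enone
Product: 20 C13 methyl ketone (C9–CH2CH2C(=O)CH3; rest as in 17)
Conditions: [(Ph3P)CuH]6, H2O, toluene, rt
Reagents that add atoms: none
Why: Copper hydride conjugate reduction is selective for the disubstituted enone and leaves silyl enol ether and ethers alone; the copper enolate is protonated by the added water to the methyl ketone.

Step 16
Reactants: 20 C13 methyl ketone; 21 trimethyl phosphonoacetate
Product: 22 methyl (13E)-enoate (C6=C7 OTBS enol ether; 2-OTBS; 3-OPMB)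
Conditions: NaH, THF, 0 → 50 °C
Reagents that add atoms: trimethyl phosphonoacetate 21, COC(=O)CP(=O)(OC)OC
Why: Horner–Wadsworth–Emmons olefination of the methyl ketone gives the trisubstituted enoate with the (E)-isomer (ester trans to C12) expected to predominate; the minor (Z)-isomer is removed by chromatography here or after step 18.

Step 17
Reactants: 22 methyl (13E)-enoate
Product: 24 7-ketone methyl ester (C8 methyl equatorial; 2-OTBS; 3-OPMB), via 8-epi ketone 23 (not isolated)
Conditions: Bu4NF, AcOH, THF, 0 °C; then K2CO3 (cat.), MeOH, rt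
Reagents that add atoms: none
Why: Fluoride cleaves the silyl enol ether much faster than the secondary alkyl TBS ether (protonation at C6), and base-mediated enolisation towards C8 then moves the C8 methyl from the axial position, syn-diaxial to C20, to the equatorial one; this thermodynamic epimerisation provides the axial H-8 needed in step 20.

Step 18
Reactants: 24 7-ketone methyl ester
Product: 26 7,15-diol (axial 7-OH cis to the C8 methyl; 2-OTBS; 3-OPMB), via 7-hydroxy ester 25 (not isolated)
Conditions: LiBH(s-Bu)3, THF, −78 °C; then i-Bu2AlH, −78 → −20 °C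
Reagents that add atoms: none
Why: The bulky borohydride attacks the C7 ketone from the equatorial direction, as with 2-methylcyclohexanones, to give the axial alcohol and leaves the β,β-disubstituted enoate untouched at −78 °C; the aluminium hydride then reduces the ester to the allylic alcohol in the same flask.

Step 19
Reactants: 26 7,15-diol
Product: 27 15-acetate with free axial 7-OH
Conditions: Ac2O, pyridine, CH2Cl2, 0 °C
Reagents that add atoms: acetic anhydride, CC(=O)OC(C)=O
Why: Acylation without a nucleophilic catalyst is selective for the primary allylic hydroxyl over the axial secondary C7 hydroxyl, which is flanked by the C8 methyl group.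

Step 20
Reactants: 27 15-acetate with free axial 7-OH
Product: 28 7,13-diene acetate (2-OTBS; 3-OPMB)
Conditions: POCl3, pyridine, 0 → 60 °C
Reagents that add atoms: none
Why: E2-type dehydration through the dichlorophosphate: the axial C7 leaving group is anti-periplanar to the axial hydrogens on C8 and C6, and loss of H-8 should prevail because it gives the more substituted C7=C8 alkene and because axial H-6 is shielded by the axial C4 methyl and C20.

Step 21
Reactants: 28 7,13-diene acetate
Product: 29 C2 alcohol (3-OPMB; 15-OAc)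
Conditions: HF·pyridine, pyridine, THF, 0 °C → rt
Reagents that add atoms: none
Why: Buffered HF removes the secondary TBS ether; the allylic acetate, the PMB ether and both trisubstituted alkenes are stable to it.

Step 22
Reactants: 29 C2 alcohol
Product: 30 2-ketone 3-PMB ether
Conditions: Dess–Martin periodinane, pyridine, CH2Cl2, rt
Reagents that add atoms: none
Why: Dess–Martin oxidation of the equatorial C2 alcohol under buffered, non-enolising conditions, so that C3, now α to the carbonyl, is not epimerised.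

Step 23
Reactants: 30 2-ketone 3-PMB ether
Product: 31 (3S,5S,9R,10S,13E)-3-hydroxy-2-oxolabda-7,13-dien-15-yl acetate (CNP0164008.1)
Conditions: DDQ, CH2Cl2/pH 7 buffer, 0 °C
Reagents that add atoms: none
Why: Oxidative cleavage of the PMB ether by DDQ in wet solvent at neutral pH frees the C3 hydroxyl without acid or base, which avoids α-ketol isomerisation and acetate migration or hydrolysis.

Compound list
1 | (S)-pantolactone | CC1(C)COC(=O)[C@H]1O | starting material
2 | (2S)-3,3-dimethylbutane-1,2,4-triol | OC[C@@H](O)C(C)(C)CO | intermediate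
3 | [(2S,4S)-2-(4-methoxyphenyl)-5,5-dimethyl-1,3-dioxan-4-yl]methanol | OC[C@H]1O[C@@H](c2ccc(OC)cc2)OCC1(C)C | intermediate
4 | triethyl{[(2S,4S)-2-(4-methoxyphenyl)-5,5-dimethyl-1,3-dioxan-4-yl]methoxy}silane | CC[Si](CC)(CC)OC[C@H]1O[C@@H](c2ccc(OC)cc2)OCC1(C)C | intermediate
5 | (3S)-3-[(4-methoxybenzyl)oxy]-2,2-dimethyl-4-[(triethylsilyl)oxy]butan-1-ol | CC[Si](CC)(CC)OC[C@@H](OCc1ccc(OC)cc1)C(C)(C)CO | intermediate
6 | (3S)-3-[(4-methoxybenzyl)oxy]-2,2-dimethyl-4-[(triethylsilyl)oxy]butanal | CC[Si](CC)(CC)OC[C@@H](OCc1ccc(OC)cc1)C(C)(C)C=O | intermediate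
7 | diethyl (2-oxobutyl)phosphonate | CCC(=O)CP(=O)(OCC)OCC | starting material
8 | (4E,7S)-7-[(4-methoxybenzyl)oxy]-6,6-dimethyl-8-[(triethylsilyl)oxy]oct-4-en-3-one | CCC(=O)/C=C/C(C)(C)[C@H](OCc1ccc(OC)cc1)CO[Si](CC)(CC)CC | intermediate
9 | (2S,4E)-2-[(4-methoxybenzyl)oxy]-3,3-dimethyl-6-oxooct-4-enal | CCC(=O)/C=C/C(C)(C)[C@H](OCc1ccc(OC)cc1)C=O | intermediate
10 | methyl 3-methylbut-2-enoate | COC(=O)C=C(C)C | starting material
11 | lithium dienolate of 10 (lithium 1-methoxy-3-methylbuta-1,3-dien-1-olate, not isolated) | [Li]OC(OC)=CC(C)=C | intermediate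
12 | [(1-methoxy-3-methylbuta-1,3-dien-1-yl)oxy]trimethylsilane | C=C(C)C=C(OC)O[Si](C)(C)C | intermediate
13 | methyl (2E,5S,6S,8E)-5-hydroxy-6-[(4-methoxybenzyl)oxy]-3,7,7-trimethyl-10-oxododeca-2,8-dienoate | COC(=O)/C=C(\C)C[C@H](O)[C@@H](OCc1ccc(OC)cc1)C(C)(C)/C=C/C(=O)CC | intermediate
14 | methyl (2E,5S,6S,8E,10Z)-5,10-bis[(tert-butyldimethylsilyl)oxy]-6-[(4-methoxybenzyl)oxy]-3,7,7-trimethyldodeca-2,8,10-trienoate | COC(=O)/C=C(\C)C[C@H](O[Si](C)(C)C(C)(C)C)[C@@H](OCc1ccc(OC)cc1)C(C)(C)/C=C/C(O[Si](C)(C)C(C)(C)C)=C/C | intermediate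
15 | (2E,5S,6S,8E,10Z)-5,10-bis[(tert-butyldimethylsilyl)oxy]-6-[(4-methoxybenzyl)oxy]-3,7,7-trimethyldodeca-2,8,10-trien-1-ol | OC/C=C(\C)C[C@H](O[Si](C)(C)C(C)(C)C)[C@@H](OCc1ccc(OC)cc1)C(C)(C)/C=C/C(O[Si](C)(C)C(C)(C)C)=C/C | intermediate
16 | (2E,5S,6S,8E,10Z)-5,10-bis[(tert-butyldimethylsilyl)oxy]-6-[(4-methoxybenzyl)oxy]-3,7,7-trimethyldodeca-2,8,10-trienal (cycloaddition precursor) | O=C/C=C(\C)C[C@H](O[Si](C)(C)C(C)(C)C)[C@@H](OCc1ccc(OC)cc1)C(C)(C)/C=C/C(O[Si](C)(C)C(C)(C)C)=C/C | intermediate
17 | trans-decalin aldehyde: 2-OTBS and 3-OPMB trans and equatorial, C6=C7 OTBS enol ether, C8 methyl, C9 formyl and C20 on one face, H-5 on the other | O=C[C@@H]1[C@H](C)C(O[Si](C)(C)C(C)(C)C)=C[C@@H]2C(C)(C)[C@H](OCc3ccc(OC)cc3)[C@@H](O[Si](C)(C)C(C)(C)C)C[C@@]12C | intermediate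
18 | dimethyl (2-oxopropyl)phosphonate | COP(=O)(OC)CC(C)=O | starting material
19 | (11E)-enone: 17 with C9–CH=CH–C(=O)CH3 in place of the formyl group | CC(=O)/C=C/[C@@H]1[C@H](C)C(O[Si](C)(C)C(C)(C)C)=C[C@@H]2C(C)(C)[C@H](OCc3ccc(OC)cc3)[C@@H](O[Si](C)(C)C(C)(C)C)C[C@@]12C | intermediate
20 | C13 methyl ketone: 19 with saturated C11–C12 | CC(=O)CC[C@@H]1[C@H](C)C(O[Si](C)(C)C(C)(C)C)=C[C@@H]2C(C)(C)[C@H](OCc3ccc(OC)cc3)[C@@H](O[Si](C)(C)C(C)(C)C)C[C@@]12C | intermediate
21 | trimethyl phosphonoacetate | COC(=O)CP(=O)(OC)OC | starting material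
22 | methyl (13E)-enoate with C6=C7 OTBS enol ether, 2-OTBS, 3-OPMB, C8 methyl cis to C20 | COC(=O)/C=C(\C)CC[C@@H]1[C@H](C)C(O[Si](C)(C)C(C)(C)C)=C[C@@H]2C(C)(C)[C@H](OCc3ccc(OC)cc3)[C@@H](O[Si](C)(C)C(C)(C)C)C[C@@]12C | intermediate
23 | 8-epi 7-ketone (C8 methyl axial, cis to C20; not isolated) | COC(=O)/C=C(\C)CC[C@@H]1[C@H](C)C(=O)C[C@@H]2C(C)(C)[C@H](OCc3ccc(OC)cc3)[C@@H](O[Si](C)(C)C(C)(C)C)C[C@@]12C | intermediate
24 | 7-ketone methyl ester, C8 methyl equatorial (trans to C20 and to the C9 side chain) | COC(=O)/C=C(\C)CC[C@@H]1[C@@H](C)C(=O)C[C@@H]2C(C)(C)[C@H](OCc3ccc(OC)cc3)[C@@H](O[Si](C)(C)C(C)(C)C)C[C@@]12C | intermediate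
25 | 7-hydroxy ester, axial 7-OH cis to the C8 methyl (not isolated) | COC(=O)/C=C(\C)CC[C@@H]1[C@@H](C)[C@@H](O)C[C@@H]2C(C)(C)[C@H](OCc3ccc(OC)cc3)[C@@H](O[Si](C)(C)C(C)(C)C)C[C@@]12C | intermediate
26 | 7,15-diol, axial 7-OH cis to the C8 methyl, (13E) | OC/C=C(\C)CC[C@@H]1[C@@H](C)[C@@H](O)C[C@@H]2C(C)(C)[C@H](OCc3ccc(OC)cc3)[C@@H](O[Si](C)(C)C(C)(C)C)C[C@@]12C | intermediate
27 | 15-acetate of 26 with free 7-OH | CC(=O)OC/C=C(\C)CC[C@@H]1[C@@H](C)[C@@H](O)C[C@@H]2C(C)(C)[C@H](OCc3ccc(OC)cc3)[C@@H](O[Si](C)(C)C(C)(C)C)C[C@@]12C | intermediate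
28 | 2-OTBS, 3-OPMB labda-7,13E-dien-15-yl acetate | CC(=O)OC/C=C(\C)CC[C@@H]1C(C)=CC[C@@H]2C(C)(C)[C@H](OCc3ccc(OC)cc3)[C@@H](O[Si](C)(C)C(C)(C)C)C[C@@]12C | intermediate
29 | 2-hydroxy-3-OPMB labda-7,13E-dien-15-yl acetate (2-OH equatorial, trans to 3-OPMB) | CC(=O)OC/C=C(\C)CC[C@@H]1C(C)=CC[C@@H]2C(C)(C)[C@H](OCc3ccc(OC)cc3)[C@@H](O)C[C@@]12C | intermediate
30 | 2-oxo-3-OPMB labda-7,13E-dien-15-yl acetate | CC(=O)OC/C=C(\C)CC[C@@H]1C(C)=CC[C@@H]2C(C)(C)[C@H](OCc3ccc(OC)cc3)C(=O)C[C@@]12C | intermediate
31 | (3S,5S,9R,10S,13E)-3-hydroxy-2-oxolabda-7,13-dien-15-yl acetate | CC(=O)OC/C=C(\C)CC[C@@H]1C(C)=CC[C@@H]2C(C)(C)[C@H](O)C(=O)C[C@@]12C | target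

Total step count: 23 (22 in the main line plus step 8, the preparation of dienolate 12).
Longest linear sequence: 22 steps from (S)-pantolactone (steps 1–7 and 9–23).

Steps most likely to fail

Step 13 (cycloaddition). The ring closure may be too slow, because the C5–C10 bond joins a fully substituted dienophile carbon to a neopentyl diene terminus. The Lewis acid may instead cause intermolecular aldol addition of the silyl enol ether to the complexed aldehyde or loss of the enol silyl group, and closure through the exo arrangement would give the cis-decalin. The fallback moves the cycloaddition to the ester oxidation level, where no aldehyde and no Lewis acid are present. It sets out from trienoate 14, which is heated in o-dichlorobenzene (about 200 °C, radical inhibitor, base-washed glass) to give the methyl ester cycloadduct F1. Reduction with LiAlH4 gives the primary alcohol F2, and Dess–Martin oxidation with pyridine buffer returns to the route at aldehyde 17.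

Step 20 (dehydration). Elimination may take the axial H-6 instead of H-8 and give the C6=C7 alkene, or the dichlorophosphate may ionise and rearrange. The fallback replaces elimination by reduction of an enol triflate. It sets out from ketone 24, which with Tf2O and 2,6-di-tert-butyl-4-methylpyridine should give the more substituted C7=C8 enol triflate F3 under equilibrating conditions. Pd(OAc)2/PPh3 with HCO2H and Bu3N in DMF replaces the triflate by hydrogen to give the 7,13-diene ester F4, i-Bu2AlH gives the allylic alcohol F5, and acetylation (Ac2O, pyridine) returns to the route at 28.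

Step 9 (vinylogous aldol). Chelation control may be lost, giving the C2 epimer whose silyl ether would have to be axial in step 13. The enone may also be consumed, by conjugate addition of the new C2 oxygen to C5 (five-membered ether) or of the dienolate. The fallback inverts the order of events so that the aldol is run on an aldehyde without enone, at the cost of more steps. It sets out from alcohol 5, which is acetylated to the acetate F6. Swern oxidation of its TES ether gives the aldehyde F7, and the same MgBr2·OEt2-mediated addition of 12 gives the hydroxy ester F8. Silylation (t-BuMe2SiOTf, 2,6-lutidine) gives the TBS ether F9, K2CO3 in MeOH removes the acetate to give the primary alcohol F10, Dess–Martin oxidation gives the aldehyde F11, and olefination with 7 (NaH, THF) gives the enone F12. Treatment of F12 with t-BuMe2SiOTf and Et3N returns to the route at 14.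

Further compounds
F1 | step 13 | methyl ester cycloadduct (17 with CO2CH3 in place of the formyl group) | COC(=O)[C@@H]1[C@H](C)C(O[Si](C)(C)C(C)(C)C)=C[C@@H]2C(C)(C)[C@H](OCc3ccc(OC)cc3)[C@@H](O[Si](C)(C)C(C)(C)C)C[C@@]12C
F2 | step 13 | primary alcohol (17 with CH2OH in place of the formyl group) | OC[C@@H]1[C@H](C)C(O[Si](C)(C)C(C)(C)C)=C[C@@H]2C(C)(C)[C@H](OCc3ccc(OC)cc3)[C@@H](O[Si](C)(C)C(C)(C)C)C[C@@]12C
F3 | step 20 | C7=C8 enol triflate of 24 | COC(=O)/C=C(\C)CC[C@@H]1C(C)=C(OS(=O)(=O)C(F)(F)F)C[C@@H]2C(C)(C)[C@H](OCc3ccc(OC)cc3)[C@@H](O[Si](C)(C)C(C)(C)C)C[C@@]12C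
F4 | step 20 | methyl 2-OTBS-3-OPMB-labda-7,13E-dien-15-oate | COC(=O)/C=C(\C)CC[C@@H]1C(C)=CC[C@@H]2C(C)(C)[C@H](OCc3ccc(OC)cc3)[C@@H](O[Si](C)(C)C(C)(C)C)C[C@@]12C
F5 | step 20 | 2-OTBS-3-OPMB-labda-7,13E-dien-15-ol | OC/C=C(\C)CC[C@@H]1C(C)=CC[C@@H]2C(C)(C)[C@H](OCc3ccc(OC)cc3)[C@@H](O[Si](C)(C)C(C)(C)C)C[C@@]12C
F6 | step 9 | (3S)-3-[(4-methoxybenzyl)oxy]-2,2-dimethyl-4-[(triethylsilyl)oxy]butyl acetate | CC[Si](CC)(CC)OC[C@@H](OCc1ccc(OC)cc1)C(C)(C)COC(C)=O
F7 | step 9 | (3S)-3-[(4-methoxybenzyl)oxy]-2,2-dimethyl-4-oxobutyl acetate | O=C[C@@H](OCc1ccc(OC)cc1)C(C)(C)COC(C)=O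
F8 | step 9 | methyl (2E,5S,6S)-8-acetoxy-5-hydroxy-6-[(4-methoxybenzyl)oxy]-3,7,7-trimethyloct-2-enoate | COC(=O)/C=C(\C)C[C@H](O)[C@@H](OCc1ccc(OC)cc1)C(C)(C)COC(C)=O
F9 | step 9 | methyl (2E,5S,6S)-8-acetoxy-5-[(tert-butyldimethylsilyl)oxy]-6-[(4-methoxybenzyl)oxy]-3,7,7-trimethyloct-2-enoate | COC(=O)/C=C(\C)C[C@H](O[Si](C)(C)C(C)(C)C)[C@@H](OCc1ccc(OC)cc1)C(C)(C)COC(C)=O
F10 | step 9 | methyl (2E,5S,6S)-5-[(tert-butyldimethylsilyl)oxy]-8-hydroxy-6-[(4-methoxybenzyl)oxy]-3,7,7-trimethyloct-2-enoate | COC(=O)/C=C(\C)C[C@H](O[Si](C)(C)C(C)(C)C)[C@@H](OCc1ccc(OC)cc1)C(C)(C)CO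
F11 | step 9 | methyl (2E,5S,6S)-5-[(tert-butyldimethylsilyl)oxy]-6-[(4-methoxybenzyl)oxy]-3,7,7-trimethyl-8-oxooct-2-enoate | COC(=O)/C=C(\C)C[C@H](O[Si](C)(C)C(C)(C)C)[C@@H](OCc1ccc(OC)cc1)C(C)(C)C=O
F12 | step 9 | methyl (2E,5S,6S,8E)-5-[(tert-butyldimethylsilyl)oxy]-6-[(4-methoxybenzyl)oxy]-3,7,7-trimethyl-10-oxododeca-2,8-dienoate | COC(=O)/C=C(\C)C[C@H](O[Si](C)(C)C(C)(C)C)[C@@H](OCc1ccc(OC)cc1)C(C)(C)/C=C/C(=O)CC
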